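**Retrosynthetic overview**
- Only the dihydropyran ring is built, and it is closed last: an inverse-demand oxa-[4+2] cycloaddition between the strained E-4,5-alkene of (−)-β-caryophyllene and 2-isobutylidenesyncarpic acid forms the C4–O and C5–C bonds and three stereocentres at once. The cyclobutane/nine-membered bicycle and the cyclohexanetrione ring are bought.
- The heterodiene is not made from an aldehyde. It is released in the flask by a 1,5-hydrogen shift from its dienol tautomer, 2-(2-methylprop-1-enyl)syncarpic acid.
- Key C–C disconnection: dione α-carbon / alkenyl carbon, both nucleophilic in their normal form. The dione carbon is used with reversed polarity as an enolonium equivalent (phenyliodonium ylide) and coupled with an alkenylboronic acid.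
- The ylide comes from syncarpic acid and PhI(OAc)2.

Assumption: 1, 3 and 5 are bought as catalogue compounds, 5 as the natural (−)-(1R,9S) enantiomer.

**Route**

Step 1
Reactants: 1 syncarpic acid
Product: 2 phenyliodonium ylide of syncarpic acid
Conditions: PhI(OAc)2 (1.05 equiv), KOH (2.1 equiv), MeOH, 0 °C, 1 h; precipitate filtered off
Reagents that add atoms: (diacetoxyiodo)benzene, CC(=O)OI(OC(C)=O)c1ccccc1
Why: Ligand exchange of the acidic dione on trivalent iodine followed by deprotonation gives the doubly carbonyl-stabilised phenyliodonium ylide (standard iodonium-ylide formation for cyclic 1,3-diones), which converts the normally nucleophilic dione α-carbon into an enolonium equivalent; no stereocentre is formed.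

Step 2
Reactants: 2 phenyliodonium ylide of syncarpic acid; 3 (2-methylprop-1-en-1-yl)boronic acid
Product: 4 2-(2-methylprop-1-enyl)syncarpic acid
Conditions: 3 (1.5 equiv), Pd(P(t-Bu)3)2 (5 mol %), LiOH·H2O (3 equiv), degassed DME/H2O 4:1, 25 °C, 4 h; then aq. AcOH to pH 4, acid–base extraction
Reagents that add atoms: none
Why: Proposed new method: zerovalent palladium inserts into the enolate-carbon–iodine bond of the trivalent-iodine zwitterion with loss of iodobenzene, the resulting C-bound palladium dione enolate transmetalates with the hydroxide-activated alkenylboronate, and reductive elimination joins the dione α-carbon (acting as the electrophile, an enolonium equivalent) to the nucleophilic alkenyl carbon, the dienolate being protonated at work-up; the closest known reaction type is the Suzuki–Miyaura-type arylation of phenyliodonium ylides of cyclic 1,3-dicarbonyl compounds and of alkenyl(aryl)iodonium salts, here extended to an alkenylboronic acid, and no stereocentre is formed.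

Step 3
Reactants: 4 2-(2-methylprop-1-enyl)syncarpic acid; 5 (−)-β-caryophyllene
Product: 7 myrtucommulone K, via isobutylidenesyncarpic acid 6 (not isolated)
Conditions: 5 (2 equiv), AcOH (10 mol %), PhMe, 60 °C, 16 h; chromatography
Reagents that add atoms: none
Why: A 1,5-hydrogen shift (dienol-to-enone tautomerisation, catalysed by AcOH) turns 4 into the electron-poor 1-oxadiene 6, which is trapped by the strained E-alkene of 5 in an inverse-electron-demand hetero-Diels–Alder reaction: oxygen bonds to the more substituted C4 and the isopropyl-bearing carbon to C5, suprafacial addition to the E-alkene gives the trans ring fusion, attack on the exposed alkene face (the face that peracids epoxidise) sets 4R and 5S, the E-oxadiene geometry with the C4-methyl/C6 side of the alkene under the dione sets the R configuration at the isopropyl-bearing carbon, C1 and C9 are carried over unchanged from 5, and the minor diastereomers (other alkene face, epimer at the isopropyl-bearing carbon) are removed by chromatography.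

**Compound list**

1 | syncarpic acid, enol form: 5-hydroxy-2,2,6,6-tetramethylcyclohex-4-ene-1,3-dione (achiral) | CC1(C)C(=O)C=C(O)C(C)(C)C1=O | starting material
2 | phenyliodonium ylide of syncarpic acid: 4,4,6,6-tetramethyl-3,5-dioxo-2-(phenyliodonio)cyclohex-1-en-1-olate (achiral zwitterion) | CC1(C)C(=O)C([I+]c2ccccc2)=C([O-])C(C)(C)C1=O | intermediate
3 | (2-methylprop-1-en-1-yl)boronic acid | CC(C)=CB(O)O | starting material
4 | 2-(2-methylprop-1-enyl)syncarpic acid: 5-hydroxy-2,2,6,6-tetramethyl-4-(2-methylprop-1-en-1-yl)cyclohex-4-ene-1,3-dione (achiral) | CC(C)=CC1=C(O)C(C)(C)C(=O)C(C)(C)C1=O | intermediate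
5 | (−)-β-caryophyllene: (1R,4E,9S)-4,11,11-trimethyl-8-methylidenebicyclo[7.2.0]undec-4-ene | C/C1=C\CCC(=C)[C@H]2CC(C)(C)[C@@H]2CC1 | starting material
6 | isobutylidenesyncarpic acid: 2,2,4,4-tetramethyl-6-(2-methylpropylidene)cyclohexane-1,3,5-trione (achiral) | CC(C)C=C1C(=O)C(C)(C)C(=O)C(C)(C)C1=O | intermediate
7 | myrtucommulone K: dihydropyran trans-fused across C4–C5 of the caryophyllane skeleton (O on C4, isopropyl-bearing CH on C5) and fused to the tetramethylcyclohexenedione; 8(13)-methylene retained; 1R,4R,5S,9S (caryophyllane numbering) and R at the isopropyl-bearing carbon | C=C1CC[C@H]2[C@@H](C(C)C)C3=C(O[C@]2(C)CC[C@@H]2[C@@H]1CC2(C)C)C(C)(C)C(=O)C(C)(C)C3=O | target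

**Step count and risks**

Total step count: 3. Longest linear sequence: 3 steps (1 → 2 → 4 → 7).

Steps most likely to fail:

Step 2 (highest risk). The palladium coupling on the zwitterion is an untested extension of the known arylations; protodeiodination back to 1 or phenyl transfer could compete. Fallback, setting out from 2 and coming back to the route at 7: the ylide is alkylated without palladium by triisobutylborane in THF at 0 to 25 °C. The ylide carbon attacks boron, an isobutyl group undergoes a 1,2-shift with loss of iodobenzene, and hydrolysis of the boron enolate gives 2-isobutylsyncarpic acid F2. F2 is then dehydrogenated with TEMPO and Ag2O in toluene in the presence of 5, so that 6 is generated oxidatively instead of by tautomerisation and is trapped to give 7.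

Step 3. The dienol may convert to 6 only slowly or condense with itself, and the cycloaddition is expected to give a diastereomer mixture from which 7 must be separated. Fallback, setting out from 4 and coming back at 7: 4 (in equilibrium with 6) is treated with PhSO2Na and AcOH in aqueous EtOH to give the crystalline sulfone adduct 5-hydroxy-2,2,6,6-tetramethyl-4-[2-methyl-1-(phenylsulfonyl)propyl]cyclohex-4-ene-1,3-dione F3. After recrystallisation, F3 is heated with 5 and solid NaHCO3 in toluene at 80 °C; retro-Michael loss of sulfinate releases 6 slowly at low concentration, and cycloaddition gives 7.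

Step 1. The ylide of this hindered trione may form poorly or rearrange on handling (phenyl shift from iodine to oxygen). Fallback, setting out from 1 (together with 3) and coming back at 4: the polarity of both partners is exchanged. Boronic acid 3 is converted with PhI(OAc)2 and BF3·OEt2 (CH2Cl2, 0 °C, then aqueous NaBF4) into (2-methylprop-1-en-1-yl)(phenyl)iodonium tetrafluoroborate F1, a vinyl-cation equivalent. F1 alkenylates the potassium enolate of 1 (t-BuOK, THF, −78 to 0 °C) by ligand coupling on trivalent iodine to give 4 directly.

**Further compounds**

F1 | step 1 | (2-methylprop-1-en-1-yl)(phenyl)iodonium tetrafluoroborate | CC(C)=C[I+]c1ccccc1.F[B-](F)(F)F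
F2 | step 2 | 2-isobutylsyncarpic acid: 5-hydroxy-2,2,6,6-tetramethyl-4-(2-methylpropyl)cyclohex-4-ene-1,3-dione | CC(C)CC1=C(O)C(C)(C)C(=O)C(C)(C)C1=O
F3 | step 3 | 5-hydroxy-2,2,6,6-tetramethyl-4-[2-methyl-1-(phenylsulfonyl)propyl]cyclohex-4-ene-1,3-dione (racemic) | CC(C)C(C1=C(O)C(C)(C)C(=O)C(C)(C)C1=O)S(=O)(=O)c1ccccc1
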